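(The numbers are those of an exercise; the rest is arithmetic.)

I cannot integrate this flask by hand: L, D and X move together, and each rate multiplies concentrations that are themselves moving.

    L.D → Z (k1 = 0.094 s⁻¹)
    D ⇌ X, rate k2*([D] - [X]/K2) per volume of the first phase (K2 = 0.78, k2 = 0.059 s⁻¹)
    L.D ⇌ E (K3 = 7.8, k3 = 0.020 s⁻¹)
    L.D ⇌ J, rate k4*([L.D] - [J]/K4) per volume of the first phase (K4 = 20, k4 = 0.047 s⁻¹)
    2 L → L2 (k5 = 0.23 M⁻¹ s⁻¹)
    L + D → L.D (k6 = 13 M⁻¹ s⁻¹)

L 0.082 M; X 1.00 equiv; time 1.5 min; volume of the second phase over the first 1.0

- in percentages every species weighs as the L in it: one L2 counts as two
- for L.D the J are counted in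
- two of one species on the left: rate k times its square, two consumed each time
- in the second phase: X, J; everything else is in the first
- charges count per volume of the first phase; a concentration in a rate is the amount of a species over the volume of its own phase; every rate counts per litre of the first phase
- run time (flask): 1.5 min

- larch: doubling the transfer coefficient of step 4, all else as stated
- ash: doubling the transfer coefficient of step 2, all else as stated
- birch: doubling the amount of X, all else as stated

1. L.D and J together at 1.5 min, in percent of the L charged
2. the change that raises the amount of L.D and J together at 1.5 min, in percent of the L charged most ("none" if none brings more than 2 percentage points) (larch / ash / birch / none)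
3. amount of L.D and J together at 1.5 min, in percent of the L charged, after ash

I can still ask a question that needs no clock. L.D in the first phase has three exits: to Z, to E, and across into the second phase as J. Each exit runs at a constant times the same concentration of L.D, so when I divide one rate by the sum of the three, both concentration and time drop out:

escape share = 0.047 s⁻¹ / (0.094 s⁻¹ + 0.020 s⁻¹ + 0.047 s⁻¹) = 0.292

This is the escape share, the fraction of departing L.D that leaves as J, which the field calls a selectivity. The time constant of L.D is 6.21 s, shorter than the run, so what is formed has time to branch. I neglect the slow return of J for now.

The yield is then the share times the L captured as L.D. D lasts 0.65 s against L, so capture runs at the rate X crosses over, and L2 competes with it. With the charges as they stand: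

delivery of X = 0.00620 M s⁻¹, loss of L to L2 = 0.00309 M s⁻¹

loss share at the start = 0.333

The loss falls as L falls. As a guess, I take its average over the run as 0.5 of the starting share, so the captured fraction is 0.834.

flask: 0.292 × 0.834 = 24.4 %

ash: the share stays, the captured fraction becomes 0.900, giving 26.3 %

larch: the share becomes 0.452, giving 37.7 %

So I commit to larch.

The forecast gives 22.3 %, larch and 24.5 % after ash, holding that in the second phase “it largely survives while the L.D left behind goes mainly to Z”.

The simulation gives 21.3 %, and 22.8 % after ash. Larch gains 9.4 percentage points, ash 1.5 points and birch 2.1 points, so the answer is larch.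

In this flask L2 holds 20.9 % of the L at 1.50 min, and the share of the remainder is 23.1 % against 21.3 %. The total stays low because L.D goes to Z while its crossing is slow: the run without the path to Z gives 56.7 %, and the run with fast crossing gives 52.1 %. J returns to L.D at 0.00235 s⁻¹ and E at 0.00256 s⁻¹, and the same share of what comes back crosses again. With E at 8.74 % and J at 20.9 % at 1.50 min, and taking that ratio as lasting, J drains at 0.00135 s⁻¹. From 21.3 % that leaves 14.8 % in the flask left until 6.0 min, which reads 14.8 %.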